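The data were generated by integration with constants of no real substance; scatter was added.

Amounts first, in mM rather than percent: at 5.00 h teal holds 28.6 mM of target and violet 28.8 mM, from very different charges of substrate.

| flask | substrate | gas phase | free catalyst | remark | time |
|---|---|---|---|---|---|
| teal | 0.052 M | 4.6 mM (held) | 0.14 mol% | run made earlier |  |
| violet | 0.12 M | 4.6 mM (held) | 0.14 mol% | run made earlier |  |
| amber | 0.078 M | 4.6 mM (held) | 0.28 mol% | run made earlier |  |
| flask | 0.078 M | 4.6 mM (held) | 0.14 mol% |  | 6.0 h |

| run | time / h | target / % |
|---|---|---|
| teal | 0.417 | 7 |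
| teal | 0.667 | 11 |
| teal | 1.33 | 21 |
| teal | 2.50 | 37 |
| teal | 5.00 | 55 |
| violet | 0.417 | 1 |
| violet | 0.667 | 8 |
| violet | 1.33 | 10 |
| violet | 2.50 | 20 |
| violet | 5.00 | 24 |
| amber | 0.417 | 6 |
| amber | 1.33 | 16 |
| amber | 2.00 | 27 |
| amber | 3.00 | 37 |
| amber | 5.00 | 52 |

(each reading ± 1.5 percentage points)

- at the start none of the gas phase is in solution

1. the target standing at 6.0 h, as a percentage of the substrate charged
2. concentration of dissolved gas in solution at 6.0 h, in percent of saturation

1. Start. Over the first 1.33 h, teal makes target at 8.21 mM h⁻¹ and violet at 9.02 mM h⁻¹, and amber over the same span at 9.38 mM h⁻¹. Violet carries 2.31 times the substrate of teal but runs just 1.10 times faster, which reads as gas entering solution being the rate-limiting step. Their mean, R = 8.87 mM h⁻¹, is the early rate.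

2. Slowing. Over the last interval, teal and violet average a fraction ρ = 0.319 of R. Violet by itself runs at 0.216 of R with a target of just 24%, so its rate has fallen further than its substrate.

3. Accumulation. Let T be the target divided by R, the hours at the early rate that the target is worth. At 5.00 h, teal gives 3.22 h, violet 3.25 h and amber, at twice the loading, 4.57 h. Teal and violet bracket amber's substrate charge, so amber against them reads as a gain g = 1.41 per doubling of the loading.

4. The flask. Its loading matches teal and violet, and the last hour adds ρ of an hour, so the flask stands at 3.55 h full-rate hours. This reckoning gives 40.4% of target and, taking the rate as proportional to the gas deficit, 68.1% of saturation.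

The forecast gives 41% and 75%, on the ground that “the catalyst is probably dying”.

The flask gives 45.6% and 78.9%.

    gas phase ⇌ dissolved gas, rate k1*(csat - [dissolved gas]) (kL = 6.90 × 10⁻⁴ s⁻¹)
    substrate + free catalyst → spent catalyst (k = 0.00280 M⁻¹ s⁻¹)
    substrate + dissolved gas + free catalyst → free catalyst + target (k = 990 M⁻² s⁻¹)

The forecast stands within its margins. In full-rate hours the flask reaches 4.01 h, above the reckoned 3.55 h, and by 6.00 h its free catalyst is down to 3.43% of its charge with 54.2% of the substrate left. A neighbour flask is charged with a quarter of the loading, 0.035 mol%, so the reckoned 3.55 h divides by g for each of the two halvings, to 1.78 h, or 20.2% of target. At 6.00 h that neighbour flask stands at 23.5% of target, with 76.5% of its substrate left.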